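**Assumption:** the SMILES is taken at face value (trans-fused hydroazulene). Comments use dictyotane locants: C1/C5 ring fusion, C3-OH, C4=C17, C6-OH, C7 side chain, C9-OH, C10=C18, C11-Me, C12-OAc; the target is 1S,3R,5R,6S,7R,9S,11S,12S. TBS = tert-butyldimethylsilyl, TES = triethylsilyl.

## Retrosynthetic overview

1. C9 carbinol from CBS reduction of the 10(18)-en-9-one; the seven-membered ring is closed last, at C9–C10, by Ni/Cr (Nozaki–Hiyama–Kishi) coupling of an alkenyl iodide with an aldehyde.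
2. C5–C6 bond, C4=C17 methylidene, C5/C6 stereocentres and the trans ring fusion from a Cr-mediated γ-allylation of aldehyde 23 with cyclopentenylmethyl bromide 8.
3. Bromide 8 (C1, C3) from (S)-4-silyloxycyclopentenone: cuprate addition/elimination, iododesilylation, Baylis–Hillman, Appel, CBS.
4. Aldehyde 23 (C7, C11, C12) from an Evans syn-aldol, a cis-5,6-disubstituted dihydropyranone, and anti conjugate addition of lithiodithiane.
5. Ring order: the cyclopentane is present from the start (chiral-pool enone); the cycloheptane is formed last.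

## Route

**Step 1**
Reactants: 1 (S)-4-(TBSO)cyclopent-2-en-1-one
Product: 3 (S)-4-[1-(trimethylsilyl)ethenyl]cyclopent-2-en-1-one, via silyloxy ketone 2 (not isolated)
Conditions: CH2=C(Br)SiMe3, Mg, THF, reflux; CuBr·SMe2 (10 mol %), THF, −78 °C, then 1; aq. work-up; DBU, CH2Cl2, 0 °C
Reagents that add atoms: (1-bromoethenyl)trimethylsilane, C=C(Br)[Si](C)(C)C
Why: Cu-catalysed conjugate addition of the Grignard reagent occurs anti to the 4-silyloxy group and E1cB loss of silanol then moves the enone, so the OTBS stereocentre is traded for the C1 stereocentre (S).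

**Step 2**
Reactants: 3 (S)-4-[1-(trimethylsilyl)ethenyl]cyclopent-2-en-1-one
Product: 4 (S)-4-(1-iodoethenyl)cyclopent-2-en-1-one
Conditions: NIS, MeCN, 0 °C → rt, dark
Reagents that add atoms: N-iodosuccinimide, O=C1CCC(=O)N1I
Why: Electrophilic ipso-iododesilylation of the vinylsilane (β-silyl cation) is selective because the enone alkene is electron-poor.

**Step 3**
Reactants: 4 (S)-4-(1-iodoethenyl)cyclopent-2-en-1-one
Product: 5 (S)-2-(hydroxymethyl)-4-(1-iodoethenyl)cyclopent-2-en-1-one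
Conditions: 37% aq. HCHO, imidazole (cat.), THF/H2O, rt
Reagents that add atoms: formaldehyde, C=O
Why: Morita–Baylis–Hillman hydroxymethylation at the enone α-carbon installs C17 under mild, weakly basic conditions that leave the γ-stereocentre alone.

**Step 4**
Reactants: 5 (S)-2-(hydroxymethyl)-4-(1-iodoethenyl)cyclopent-2-en-1-one
Product: 6 (S)-2-(bromomethyl)-4-(1-iodoethenyl)cyclopent-2-en-1-one
Conditions: CBr4, PPh3, CH2Cl2, −20 → 0 °C
Reagents that add atoms: carbon tetrabromide, BrC(Br)(Br)Br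
Why: Appel reaction converts the primary allylic alcohol into the bromide by SN2 displacement of the oxyphosphonium group.

**Step 5**
Reactants: 6 (S)-2-(bromomethyl)-4-(1-iodoethenyl)cyclopent-2-en-1-one
Product: 7 (1R,4S)-2-(bromomethyl)-4-(1-iodoethenyl)cyclopent-2-en-1-ol
Conditions: (S)-Me-CBS (20 mol %), catecholborane, toluene, −78 °C
Reagents that add atoms: none
Why: Corey–Bakshi–Shibata 1,2-reduction (α-substituted alkenyl arm as the large group) gives the 1R carbinol (C3), matched with hydride approach anti to the C4 substituent, i.e. the cis-1,4 alcohol.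

**Step 6**
Reactants: 7 (1R,4S)-2-(bromomethyl)-4-(1-iodoethenyl)cyclopent-2-en-1-ol
Product: 8 {[(1R,4S)-2-(bromomethyl)-4-(1-iodoethenyl)cyclopent-2-en-1-yl]oxy}(tert-butyl)dimethylsilane
Conditions: TBSOTf, 2,6-lutidine, CH2Cl2, −78 °C
Reagents that add atoms: tert-butyldimethylsilyl triflate, CC(C)(C)[Si](C)(C)OS(=O)(=O)C(F)(F)F
Why: Silylation of the secondary allylic alcohol with a hindered base leaves the allylic bromide untouched.

**Step 7**
Reactants: 9 4-methylpent-3-en-1-ol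
Product: 10 4-methylpent-3-enal
Conditions: Dess–Martin periodinane, pyridine, CH2Cl2, 0 °C; used at once
Reagents that add atoms: none
Why: Buffered Dess–Martin oxidation gives the β,γ-unsaturated aldehyde without isomerisation into conjugation.

**Step 8**
Reactants: 11 (R)-4-benzyl-3-propanoyl-1,3-oxazolidin-2-one; 10 4-methylpent-3-enal
Product: 13 (R)-4-benzyl-3-[(2R,3S)-3-hydroxy-2,6-dimethylhept-5-enoyl]-1,3-oxazolidin-2-one, via boron enolate 12 (not isolated)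
Conditions: Bu2BOTf, Et3N, CH2Cl2, −78 → 0 °C; 10, −78 → 0 °C; pH 7 buffer, MeOH, 30% H2O2
Reagents that add atoms: none
Why: Evans syn-aldol through the Z-boron enolate and a Zimmerman–Traxler chair, with the (R)-benzyl auxiliary fixing C11 and C12 (syn, 2R,3S here).

**Step 9**
Reactants: 13 (R)-4-benzyl-3-[(2R,3S)-3-hydroxy-2,6-dimethylhept-5-enoyl]-1,3-oxazolidin-2-one
Product: 14 (2R,3S)-3-hydroxy-N-methoxy-N,2,6-trimethylhept-5-enamide
Conditions: MeNH(OMe)·HCl, AlMe3, CH2Cl2, 0 °C → rt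
Reagents that add atoms: N,O-dimethylhydroxylamine hydrochloride, CNOC.Cl
Why: Aluminium-amide transamidation to the Weinreb amide, assisted by the free β-hydroxyl, proceeds without epimerisation and releases the auxiliary.

**Step 10**
Reactants: 14 (2R,3S)-3-hydroxy-N-methoxy-N,2,6-trimethylhept-5-enamide
Product: 15 (2R,3S)-N-methoxy-N,2,6-trimethyl-3-(TESO)hept-5-enamide
Conditions: TESCl, imidazole, DMF, 0 °C → rt
Reagents that add atoms: chlorotriethylsilane, CC[Si](Cl)(CC)CC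
Why: Silyl protection blocks retro-aldol and β-elimination in the next two steps.

**Step 11**
Reactants: 15 (2R,3S)-N-methoxy-N,2,6-trimethyl-3-(TESO)hept-5-enamide
Product: 16 (2R,3S)-2,6-dimethyl-3-(TESO)hept-5-enal
Conditions: DIBAL-H, THF, −78 °C; Rochelle salt
Reagents that add atoms: none
Why: Weinreb amide reduction stops at the aldehyde through the stable chelated tetrahedral intermediate.

**Step 12**
Reactants: 16 (2R,3S)-2,6-dimethyl-3-(TESO)hept-5-enal
Product: 18 (5S,6S)-5-methyl-6-(3-methylbut-2-en-1-yl)-5,6-dihydro-2H-pyran-2-one, via Z-enoate 17 (not isolated)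
Conditions: (CF3CH2O)2P(O)CH2CO2Me, KHMDS, 18-crown-6, THF, −78 °C; then 48% aq. HF, MeCN, 0 °C → rt
Reagents that add atoms: methyl 2-[bis(2,2,2-trifluoroethoxy)phosphoryl]acetate, COC(=O)CP(=O)(OCC(F)(F)F)OCC(F)(F)F
Why: Still–Gennari Z-selective Horner–Wadsworth–Emmons olefination adds C8–C9, and desilylation lets the Z-hydroxy ester lactonise to the cis-5,6-disubstituted dihydropyranone.

**Step 13**
Reactants: 18 (5S,6S)-5-methyl-6-(3-methylbut-2-en-1-yl)-5,6-dihydro-2H-pyran-2-one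
Product: 19 (4R,5S,6S)-4-(1,3-dithian-2-yl)-5-methyl-6-(3-methylbut-2-en-1-yl)oxan-2-one
Conditions: 1,3-dithiane, n-BuLi, THF, −30 °C; HMPA, −78 °C, then 18; H2O
Reagents that add atoms: 1,3-dithiane, C1CSCSC1
Why: Conjugate addition of the Corey–Seebach acyl-anion equivalent (HMPA favours 1,4) occurs on the face opposite the cis C5-methyl and C6-alkyl groups, setting C7 (R) and bringing in C6.

**Step 14**
Reactants: 19 (4R,5S,6S)-4-(1,3-dithian-2-yl)-5-methyl-6-(3-methylbut-2-en-1-yl)oxan-2-one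
Product: 20 (3R,4S,5S)-3-(1,3-dithian-2-yl)-4,8-dimethylnon-7-ene-1,5-diol
Conditions: LiAlH4, THF, 0 °C
Reagents that add atoms: none
Why: Hydride reduction opens the lactone to a primary (C9) and a secondary (C12) alcohol that are easy to tell apart.

**Step 15**
Reactants: 20 (3R,4S,5S)-3-(1,3-dithian-2-yl)-4,8-dimethylnon-7-ene-1,5-diol
Product: 22 (5S,6S,7R)-7-(1,3-dithian-2-yl)-2,6-dimethyl-9-(TESO)non-2-en-5-yl acetate, via mono-TES ether 21 (not isolated)
Conditions: TESCl (1.05 equiv), imidazole, CH2Cl2, −20 °C; then Ac2O, DMAP (cat.), rt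
Reagents that add atoms: chlorotriethylsilane, CC[Si](Cl)(CC)CC; acetic anhydride, CC(=O)OC(C)=O
Why: Selective silylation of the primary hydroxyl followed by acylation of the only remaining alcohol places the target's acetate on C12.

**Step 16**
Reactants: 22 (5S,6S,7R)-7-(1,3-dithian-2-yl)-2,6-dimethyl-9-(TESO)non-2-en-5-yl acetate
Product: 23 (5S,6S,7R)-7-formyl-2,6-dimethyl-9-(TESO)non-2-en-5-yl acetate
Conditions: MeI, CaCO3, MeCN/H2O (9:1), 40 °C
Reagents that add atoms: water, O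
Why: S-Alkylative dithiane hydrolysis under buffered, non-reducing conditions unmasks the C6 aldehyde without touching acetate, silyl ether or alkene.

**Step 17**
Reactants: 8 {[(1R,4S)-2-(bromomethyl)-4-(1-iodoethenyl)cyclopent-2-en-1-yl]oxy}(tert-butyl)dimethylsilane; 23 (5S,6S,7R)-7-formyl-2,6-dimethyl-9-(TESO)non-2-en-5-yl acetate
Product: 25 (5S,6S,7R)-7-{(S)-[(1R,3R,5S)-3-(TBSO)-5-(1-iodoethenyl)-2-methylidenecyclopentyl](hydroxy)methyl}-2,6-dimethyl-9-(TESO)non-2-en-5-yl acetate, via allylchromium reagent 24 (not isolated)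
Conditions: CrCl2 (4 equiv, Ni-free), THF, 0 °C → rt
Reagents that add atoms: none
Why: Nozaki–Hiyama allylation: the allylchromium attacks through its ring γ-carbon (C5) in a chair Zimmerman–Traxler transition state on the face opposite the C1 iodoethenyl and C3 OTBS groups (trans fusion, 5R), giving the anti adduct with Felkin approach to the α-branched aldehyde (6S) and shifting the alkene to C4=C17.

**Step 18**
Reactants: 25 (the C6 alcohol from step 17)
Product: 26 (5S,6S,7R)-7-{(S)-[(1R,3R,5S)-3-(TBSO)-5-(1-iodoethenyl)-2-methylidenecyclopentyl](TBSO)methyl}-2,6-dimethyl-9-(TESO)non-2-en-5-yl acetate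
Conditions: TBSOTf, 2,6-lutidine, CH2Cl2, −78 → 0 °C
Reagents that add atoms: tert-butyldimethylsilyl triflate, CC(C)(C)[Si](C)(C)OS(=O)(=O)C(F)(F)F
Why: Silylation of the hindered C6 alcohol prevents its oxidation and lactol formation with the C9 aldehyde.

**Step 19**
Reactants: 26 (the bis-TBS, C9-OTES compound from step 18)
Product: 27 (5S,6S,7R)-7-{(S)-[(1R,3R,5S)-3-(TBSO)-5-(1-iodoethenyl)-2-methylidenecyclopentyl](TBSO)methyl}-2,6-dimethyl-9-oxonon-2-en-5-yl acetate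
Conditions: (COCl)2, DMSO, CH2Cl2, −78 °C; Et3N, −78 → −30 °C
Reagents that add atoms: none
Why: Swern oxidation acts directly on the primary TES ether (silyl transfer to chloride, then ylide fragmentation) while the secondary TBS ethers are inert.

**Step 20**
Reactants: 27 (the C9 aldehyde from step 19)
Product: 29 (2S,3S)-2-[(2R,3aR,4S,5R,7RS,8aS)-2,4-bis(TBSO)-7-hydroxy-3,8-dimethylidenedecahydroazulen-5-yl]-6-methylhept-5-en-3-yl acetate, via alkenylchromium reagent 28 (not isolated)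
Conditions: CrCl2 (10 equiv), NiCl2 (1 mol %), DMSO/THF, rt, 3 mM
Reagents that add atoms: none
Why: Intramolecular Nozaki–Hiyama–Kishi coupling of the alkenyl iodide with the aldehyde closes the seven-membered ring and creates the C10 methylidene; the C9 configuration is not relied on because step 21 erases it.

**Step 21**
Reactants: 29 (the C9 epimeric allylic alcohols from step 20)
Product: 30 (2S,3S)-2-[(2R,3aR,4S,5R,8aS)-2,4-bis(TBSO)-3,8-dimethylidene-7-oxodecahydroazulen-5-yl]-6-methylhept-5-en-3-yl acetate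
Conditions: Dess–Martin periodinane, pyridine, CH2Cl2, 0 °C
Reagents that add atoms: none
Why: Buffered Dess–Martin oxidation converges both C9 epimers on the α-methylidene ketone without moving the exocyclic alkene or touching C1.

**Step 22**
Reactants: 30 (the C9 enone from step 21)
Product: 31 (2S,3S)-2-[(2R,3aR,4S,5R,7S,8aS)-2,4-bis(TBSO)-7-hydroxy-3,8-dimethylidenedecahydroazulen-5-yl]-6-methylhept-5-en-3-yl acetate
Conditions: (R)-Me-CBS (1 equiv), catecholborane, toluene, −78 °C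
Reagents that add atoms: none
Why: Reagent-controlled Corey–Bakshi–Shibata 1,2-reduction (C10 alkenyl arm large, C8 methylene small) sets 9S.

**Step 23**
Reactants: 31 (the 9S alcohol from step 22)
Product: 32 (2S,3S)-6-methyl-2-[(2R,3aR,4S,5R,7S,8aS)-2,4,7-trihydroxy-3,8-dimethylidenedecahydroazulen-5-yl]hept-5-en-3-yl acetate
Conditions: HF·pyridine, pyridine, THF, 0 °C → rt
Reagents that add atoms: none
Why: Buffered fluoride desilylation frees the C3 and C6 hydroxyls without acetate cleavage or migration.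

## Compound list

1 | (S)-4-(TBSO)cyclopent-2-en-1-one | O=C1C[C@H](O[Si](C)(C)C(C)(C)C)C=C1 | starting material
2 | (3S,4S)-3-(TBSO)-4-[1-(trimethylsilyl)ethenyl]cyclopentan-1-one | O=C1C[C@H](O[Si](C)(C)C(C)(C)C)[C@@H](C(=C)[Si](C)(C)C)C1 | intermediate (not isolated)
3 | (S)-4-[1-(trimethylsilyl)ethenyl]cyclopent-2-en-1-one | O=C1C=C[C@@H](C(=C)[Si](C)(C)C)C1 | intermediate
4 | (S)-4-(1-iodoethenyl)cyclopent-2-en-1-one | O=C1C=C[C@@H](C(I)=C)C1 | intermediate
5 | (S)-2-(hydroxymethyl)-4-(1-iodoethenyl)cyclopent-2-en-1-one | O=C1C(CO)=C[C@@H](C(I)=C)C1 | intermediate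
6 | (S)-2-(bromomethyl)-4-(1-iodoethenyl)cyclopent-2-en-1-one | O=C1C(CBr)=C[C@@H](C(I)=C)C1 | intermediate
7 | (1R,4S)-2-(bromomethyl)-4-(1-iodoethenyl)cyclopent-2-en-1-ol | BrCC1=C[C@@H](C(I)=C)C[C@H]1O | intermediate
8 | {[(1R,4S)-2-(bromomethyl)-4-(1-iodoethenyl)cyclopent-2-en-1-yl]oxy}(tert-butyl)dimethylsilane | BrCC1=C[C@@H](C(I)=C)C[C@H]1O[Si](C)(C)C(C)(C)C | intermediate
9 | 4-methylpent-3-en-1-ol | CC(C)=CCCO | starting material
10 | 4-methylpent-3-enal | CC(C)=CCC=O | intermediate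
11 | (R)-4-benzyl-3-propanoyl-1,3-oxazolidin-2-one | CCC(=O)N1[C@H](Cc2ccccc2)COC1=O | starting material
12 | (Z)-dibutylboron enolate of 11 | C/C=C(\OB(CCCC)CCCC)N1[C@H](Cc2ccccc2)COC1=O | intermediate (not isolated)
13 | (R)-4-benzyl-3-[(2R,3S)-3-hydroxy-2,6-dimethylhept-5-enoyl]-1,3-oxazolidin-2-one | CC(C)=CC[C@H](O)[C@@H](C)C(=O)N1[C@H](Cc2ccccc2)COC1=O | intermediate
14 | (2R,3S)-3-hydroxy-N-methoxy-N,2,6-trimethylhept-5-enamide | CC(C)=CC[C@H](O)[C@@H](C)C(=O)N(C)OC | intermediate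
15 | (2R,3S)-N-methoxy-N,2,6-trimethyl-3-(TESO)hept-5-enamide | CC(C)=CC[C@H](O[Si](CC)(CC)CC)[C@@H](C)C(=O)N(C)OC | intermediate
16 | (2R,3S)-2,6-dimethyl-3-(TESO)hept-5-enal | CC(C)=CC[C@H](O[Si](CC)(CC)CC)[C@@H](C)C=O | intermediate
17 | methyl (2Z,4S,5S)-4,8-dimethyl-5-(TESO)nona-2,7-dienoate | COC(=O)/C=C\[C@H](C)[C@@H](O[Si](CC)(CC)CC)CC=C(C)C | intermediate (not isolated)
18 | (5S,6S)-5-methyl-6-(3-methylbut-2-en-1-yl)-5,6-dihydro-2H-pyran-2-one | O=C1C=C[C@H](C)[C@H](CC=C(C)C)O1 | intermediate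
19 | (4R,5S,6S)-4-(1,3-dithian-2-yl)-5-methyl-6-(3-methylbut-2-en-1-yl)oxan-2-one | O=C1C[C@@H](C2SCCCS2)[C@H](C)[C@H](CC=C(C)C)O1 | intermediate
20 | (3R,4S,5S)-3-(1,3-dithian-2-yl)-4,8-dimethylnon-7-ene-1,5-diol | OCC[C@@H](C1SCCCS1)[C@H](C)[C@@H](O)CC=C(C)C | intermediate
21 | (5S,6S,7R)-7-(1,3-dithian-2-yl)-2,6-dimethyl-9-(TESO)non-2-en-5-ol | CC[Si](CC)(CC)OCC[C@@H](C1SCCCS1)[C@H](C)[C@@H](O)CC=C(C)C | intermediate (not isolated)
22 | (5S,6S,7R)-7-(1,3-dithian-2-yl)-2,6-dimethyl-9-(TESO)non-2-en-5-yl acetate | CC[Si](CC)(CC)OCC[C@@H](C1SCCCS1)[C@H](C)[C@@H](OC(C)=O)CC=C(C)C | intermediate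
23 | (5S,6S,7R)-7-formyl-2,6-dimethyl-9-(TESO)non-2-en-5-yl acetate | O=C[C@@H]([C@H](C)[C@H](CC=C(C)C)OC(C)=O)CCO[Si](CC)(CC)CC | intermediate
24 | allylchromium(III) dichloride from 8 (Cr on the former CH2Br carbon) | Cl[Cr](Cl)CC1=C[C@@H](C(I)=C)C[C@H]1O[Si](C)(C)C(C)(C)C | intermediate (not isolated)
25 | (5S,6S,7R)-7-{(S)-[(1R,3R,5S)-3-(TBSO)-5-(1-iodoethenyl)-2-methylidenecyclopentyl](hydroxy)methyl}-2,6-dimethyl-9-(TESO)non-2-en-5-yl acetate | C=C1[C@H]([C@@H](O)[C@@H]([C@H](C)[C@H](CC=C(C)C)OC(C)=O)CCO[Si](CC)(CC)CC)[C@@H](C(I)=C)C[C@H]1O[Si](C)(C)C(C)(C)C | intermediate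
26 | (5S,6S,7R)-7-{(S)-[(1R,3R,5S)-3-(TBSO)-5-(1-iodoethenyl)-2-methylidenecyclopentyl](TBSO)methyl}-2,6-dimethyl-9-(TESO)non-2-en-5-yl acetate | C=C1[C@H]([C@@H](O[Si](C)(C)C(C)(C)C)[C@@H]([C@H](C)[C@H](CC=C(C)C)OC(C)=O)CCO[Si](CC)(CC)CC)[C@@H](C(I)=C)C[C@H]1O[Si](C)(C)C(C)(C)C | intermediate
27 | (5S,6S,7R)-7-{(S)-[(1R,3R,5S)-3-(TBSO)-5-(1-iodoethenyl)-2-methylidenecyclopentyl](TBSO)methyl}-2,6-dimethyl-9-oxonon-2-en-5-yl acetate | C=C1[C@H]([C@@H](O[Si](C)(C)C(C)(C)C)[C@@H]([C@H](C)[C@H](CC=C(C)C)OC(C)=O)CC=O)[C@@H](C(I)=C)C[C@H]1O[Si](C)(C)C(C)(C)C | intermediate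
28 | alkenylchromium(III) dichloride from 27 (Cr in place of I) | C=C1[C@H]([C@@H](O[Si](C)(C)C(C)(C)C)[C@@H]([C@H](C)[C@H](CC=C(C)C)OC(C)=O)CC=O)[C@@H](C(=C)[Cr](Cl)Cl)C[C@H]1O[Si](C)(C)C(C)(C)C | intermediate (not isolated)
29 | (2S,3S)-2-[(2R,3aR,4S,5R,7RS,8aS)-2,4-bis(TBSO)-7-hydroxy-3,8-dimethylidenedecahydroazulen-5-yl]-6-methylhept-5-en-3-yl acetate (C9 epimers) | C=C1[C@@H]2[C@@H](O[Si](C)(C)C(C)(C)C)[C@@H]([C@H](C)[C@H](CC=C(C)C)OC(C)=O)CC(O)C(=C)[C@H]2C[C@H]1O[Si](C)(C)C(C)(C)C | intermediate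
30 | (2S,3S)-2-[(2R,3aR,4S,5R,8aS)-2,4-bis(TBSO)-3,8-dimethylidene-7-oxodecahydroazulen-5-yl]-6-methylhept-5-en-3-yl acetate | C=C1[C@@H]2[C@@H](O[Si](C)(C)C(C)(C)C)[C@@H]([C@H](C)[C@H](CC=C(C)C)OC(C)=O)CC(=O)C(=C)[C@H]2C[C@H]1O[Si](C)(C)C(C)(C)C | intermediate
31 | (2S,3S)-2-[(2R,3aR,4S,5R,7S,8aS)-2,4-bis(TBSO)-7-hydroxy-3,8-dimethylidenedecahydroazulen-5-yl]-6-methylhept-5-en-3-yl acetate | C=C1[C@@H]2[C@@H](O[Si](C)(C)C(C)(C)C)[C@@H]([C@H](C)[C@H](CC=C(C)C)OC(C)=O)C[C@H](O)C(=C)[C@H]2C[C@H]1O[Si](C)(C)C(C)(C)C | intermediate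
32 | (2S,3S)-6-methyl-2-[(2R,3aR,4S,5R,7S,8aS)-2,4,7-trihydroxy-3,8-dimethylidenedecahydroazulen-5-yl]hept-5-en-3-yl acetate | C=C1[C@@H]2[C@@H](O)[C@@H]([C@H](C)[C@H](CC=C(C)C)OC(C)=O)C[C@H](O)C(=C)[C@H]2C[C@H]1O | target

## Summary

Total step count: 23.
Longest linear sequence: 17 steps (9 → 32, steps 7–16 and 17–23); the other branch is 13 steps (1 → 32).

Three steps most likely to fail:

**Step 3 (Baylis–Hillman on a γ-substituted, base-sensitive enone; slow reaction or erosion at C1).** The fallback sets out from 3 and comes back at 5. Enone 3 is iodinated at the α-carbon with I2/pyridine in CH2Cl2 to give (S)-2-iodo-4-[1-(trimethylsilyl)ethenyl]cyclopent-2-en-1-one F1. Stille coupling with (tributylstannyl)methanol (Pd(PPh3)4, dioxane, 80 °C) gives (S)-2-(hydroxymethyl)-4-[1-(trimethylsilyl)ethenyl]cyclopent-2-en-1-one F2. Iododesilylation with NIS in MeCN then delivers 5, so that 4 is bypassed and C17 is introduced by cross-coupling instead of an amine-catalysed aldol.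

**Step 17 (chromium allylation; diastereocontrol at C5/C6 or low conversion with the α-branched aldehyde).** The fallback sets out from 6 and 23 and comes back at 26. The C5–C6 bond is made at the ketone oxidation level. Bromo enone 6 and aldehyde 23 are joined in an indium-mediated Barbier reaction (In powder, THF/H2O, rt), which attacks through C5. This gives (5S,6S,7R)-7-{(S)-hydroxy[(1R,5S)-5-(1-iodoethenyl)-2-methylidene-3-oxocyclopentyl]methyl}-2,6-dimethyl-9-(TESO)non-2-en-5-yl acetate F3. (S)-Me-CBS/catecholborane reduction of the C3 ketone gives (5S,6S,7R)-7-{(S)-hydroxy[(1R,3R,5S)-3-hydroxy-5-(1-iodoethenyl)-2-methylidenecyclopentyl]methyl}-2,6-dimethyl-9-(TESO)non-2-en-5-yl acetate F4. Double silylation (TBSOTf, 2,6-lutidine) returns the route at 26, bypassing 7, 8 and 25.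

**Step 20 (seven-membered ring closure by Ni/Cr coupling; oligomerisation or reduction of the iodide).** The fallback sets out from 27 and comes back at 30. Aldehyde 27 is oxidised (NaClO2, NaH2PO4, 2-methylbut-2-ene, t-BuOH/H2O) to (3R,4S,5S)-5-(acetyloxy)-3-{(S)-[(1R,3R,5S)-3-(TBSO)-5-(1-iodoethenyl)-2-methylidenecyclopentyl](TBSO)methyl}-4,8-dimethylnon-7-enoic acid F5. This is converted with 2,2'-dipyridyl disulfide/PPh3 into its S-(pyridin-2-yl) thioester F6. A Ni/Zr-mediated reductive ketone coupling of the alkenyl iodide with the thioester (NiBr2·dtbbpy, Cp2ZrCl2, Zn, DMI, rt) closes the ring as enone 30 directly, so steps 20 and 21 are bypassed.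

## Further compounds

F1 | step 3 | (S)-2-iodo-4-[1-(trimethylsilyl)ethenyl]cyclopent-2-en-1-one | O=C1C(I)=C[C@@H](C(=C)[Si](C)(C)C)C1
F2 | step 3 | (S)-2-(hydroxymethyl)-4-[1-(trimethylsilyl)ethenyl]cyclopent-2-en-1-one | O=C1C(CO)=C[C@@H](C(=C)[Si](C)(C)C)C1
F3 | step 17 | (5S,6S,7R)-7-{(S)-hydroxy[(1R,5S)-5-(1-iodoethenyl)-2-methylidene-3-oxocyclopentyl]methyl}-2,6-dimethyl-9-(TESO)non-2-en-5-yl acetate | C=C1[C@H]([C@@H](O)[C@@H]([C@H](C)[C@H](CC=C(C)C)OC(C)=O)CCO[Si](CC)(CC)CC)[C@@H](C(I)=C)CC1=O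
F4 | step 17 | (5S,6S,7R)-7-{(S)-hydroxy[(1R,3R,5S)-3-hydroxy-5-(1-iodoethenyl)-2-methylidenecyclopentyl]methyl}-2,6-dimethyl-9-(TESO)non-2-en-5-yl acetate | C=C1[C@H]([C@@H](O)[C@@H]([C@H](C)[C@H](CC=C(C)C)OC(C)=O)CCO[Si](CC)(CC)CC)[C@@H](C(I)=C)C[C@H]1O
F5 | step 20 | (3R,4S,5S)-5-(acetyloxy)-3-{(S)-[(1R,3R,5S)-3-(TBSO)-5-(1-iodoethenyl)-2-methylidenecyclopentyl](TBSO)methyl}-4,8-dimethylnon-7-enoic acid | C=C1[C@H]([C@@H](O[Si](C)(C)C(C)(C)C)[C@@H]([C@H](C)[C@H](CC=C(C)C)OC(C)=O)CC(=O)O)[C@@H](C(I)=C)C[C@H]1O[Si](C)(C)C(C)(C)C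
F6 | step 20 | S-(pyridin-2-yl) thioester of F5 | C=C1[C@H]([C@@H](O[Si](C)(C)C(C)(C)C)[C@@H]([C@H](C)[C@H](CC=C(C)C)OC(C)=O)CC(=O)Sc2ccccn2)[C@@H](C(I)=C)C[C@H]1O[Si](C)(C)C(C)(C)C
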